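**Strategy.** The route rests on disconnecting the C3–C4 bond of ring C. In the flavonol, C4 (ketone) and C3 (enol carbon bearing OH) are both carbonyl-level carbons, i.e. an oxidised acyloin, so the bond is made by umpolung. A carbene-catalysed intramolecular crossed benzoin turns the ring A aldehyde into an acyl anion that adds to a tethered aldehyde, forming C3–C4 and closing ring C as a dihydroflavonol in one operation. The precursor is a MOM-protected, C-prenylated ring A salicylaldehyde whose phenol oxygen (future O1) carries the CH(ring B aryl)–CHO unit. Oxidation of the ketol and acidic removal of four MOM ethers finish the synthesis.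

Key step: step 11

Remark: the target is achiral. C2 (and, after step 11, C3) of the intermediates are carried as racemates and diastereomer mixtures, because both centres become sp2 in step 12.
Remark: every phenol of the dialdehyde is capped as a MOM ether (no phenoxide under the basic carbene conditions, one global deprotection), and the aliphatic aldehyde is unveiled only in the step directly before ring closure.
Remark: phloroglucinol, prenyl bromide, 4-bromoresorcinol and (tert-butyldimethylsilyloxy)acetaldehyde are taken as commercial. MOM = methoxymethyl, prenyl = 3-methylbut-2-en-1-yl.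

**Route**

Step 1
Reactants: 1 phloroglucinol
Product: 2 3,5-bis(methoxymethoxy)phenol
Conditions: MOMCl (2.0 equiv), i-Pr2NEt, DMF, 0 °C to rt
Reagents that add atoms: chloromethyl methyl ether, COCCl
Why: O-alkylation of the phenoxide by the reactive α-chloro ether (Williamson type); with two equivalents the threefold-symmetric triol should give the bis-ether as the main component of a statistical mixture, separable from mono- and tris-ether by chromatography.

Step 2
Reactants: 2 3,5-bis(methoxymethoxy)phenol
Product: 3 triisopropyl[3,5-bis(methoxymethoxy)phenoxy]silane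
Conditions: TIPSCl, imidazole, DMF, rt
Reagents that add atoms: triisopropylsilyl chloride, CC(C)[Si](Cl)(C(C)C)C(C)C
Why: Standard silylation of a phenol; the bulky TIPS ether masks the oxygen that becomes O1, survives n-BuLi and does not direct lithiation.

Step 3
Reactants: 3 triisopropyl[3,5-bis(methoxymethoxy)phenoxy]silane; 4 prenyl bromide (1-bromo-3-methylbut-2-ene)
Product: 6 triisopropyl[3,5-bis(methoxymethoxy)-4-(3-methylbut-2-en-1-yl)phenoxy]silane, via aryllithium 5 (not isolated)
Conditions: n-BuLi, THF, 0 °C; then CuBr·SMe2 (10 mol%), 4, −78 °C to rt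
Reagents that add atoms: none
Why: Directed ortho-metalation takes place at the only C–H flanked by two MOM ethers, and the aryl nucleophile, relayed through copper, is alkylated at the primary carbon of the allylic bromide (SN2, no allylic transposition).

Step 4
Reactants: 6 triisopropyl[3,5-bis(methoxymethoxy)-4-(3-methylbut-2-en-1-yl)phenoxy]silane
Product: 7 3,5-bis(methoxymethoxy)-4-(3-methylbut-2-en-1-yl)phenol
Conditions: TBAF, AcOH, THF, 0 °C to rt
Reagents that add atoms: none
Why: Fluoride-induced cleavage of the aryl silyl ether leaves MOM ethers and alkene untouched and gives a symmetric phenol whose two ortho positions are equivalent.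

Step 5
Reactants: 7 3,5-bis(methoxymethoxy)-4-(3-methylbut-2-en-1-yl)phenol
Product: 8 6-hydroxy-2,4-bis(methoxymethoxy)-3-(3-methylbut-2-en-1-yl)benzaldehyde
Conditions: MgCl2, Et3N, (CH2O)n, MeCN, 80 °C; aq NH4Cl work-up
Reagents that add atoms: paraformaldehyde (formaldehyde), C=O
Why: Magnesium-mediated ortho-formylation of a phenol (Casnati–Skattebøl reaction): the magnesium phenoxide delivers formaldehyde to an ortho carbon only and a second formaldehyde oxidises the benzylic alkoxide; as both ortho positions are equivalent, a single isomer should form, with prenyl between the two MOM ethers (future C6).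

Step 6
Reactants: 9 4-bromoresorcinol (4-bromobenzene-1,3-diol)
Product: 10 1-bromo-2,4-bis(methoxymethoxy)benzene
Conditions: MOMCl, i-Pr2NEt, CH2Cl2, 0 °C to rt
Reagents that add atoms: chloromethyl methyl ether, COCCl
Why: Exhaustive O-alkylation of both phenols with the α-chloro ether under amine base.

Step 7
Reactants: 10 1-bromo-2,4-bis(methoxymethoxy)benzene; 11 (tert-butyldimethylsilyloxy)acetaldehyde
Product: 13 rac-1-[2,4-bis(methoxymethoxy)phenyl]-2-[(tert-butyldimethylsilyl)oxy]ethan-1-ol, via aryllithium 12 (not isolated)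
Conditions: n-BuLi, THF, −78 °C; then 11, −78 °C; H2O
Reagents that add atoms: none
Why: Bromine–lithium exchange is faster than ortho-deprotonation at −78 °C, and 1,2-addition of the aryllithium to the aldehyde gives the racemic benzylic alcohol with the primary oxygen already differentiated as its TBS ether.

Step 8
Reactants: 8 6-hydroxy-2,4-bis(methoxymethoxy)-3-(3-methylbut-2-en-1-yl)benzaldehyde; 13 rac-1-[2,4-bis(methoxymethoxy)phenyl]-2-[(tert-butyldimethylsilyl)oxy]ethan-1-ol
Product: 14 rac-6-{1-[2,4-bis(methoxymethoxy)phenyl]-2-[(tert-butyldimethylsilyl)oxy]ethoxy}-2,4-bis(methoxymethoxy)-3-(3-methylbut-2-en-1-yl)benzaldehyde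
Conditions: PPh3, DIAD, THF, 0 °C to rt
Reagents that add atoms: none
Why: Mitsunobu etherification: the acidic, chelated phenol of 8 is a good pronucleophile for the oxyphosphonium ion of the benzylic alcohol; the new C–O centre (future C2) is wanted racemic, so partial ionisation is harmless.

Step 9
Reactants: 14 rac-6-{1-[2,4-bis(methoxymethoxy)phenyl]-2-[(tert-butyldimethylsilyl)oxy]ethoxy}-2,4-bis(methoxymethoxy)-3-(3-methylbut-2-en-1-yl)benzaldehyde
Product: 15 rac-6-{1-[2,4-bis(methoxymethoxy)phenyl]-2-hydroxyethoxy}-2,4-bis(methoxymethoxy)-3-(3-methylbut-2-en-1-yl)benzaldehyde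
Conditions: TBAF, AcOH, THF, 0 °C to rt
Reagents that add atoms: none
Why: Fluoride cleaves the primary TBS ether, and the acetic acid buffer keeps the alkoxide from starting aryl migration or addition to the aryl aldehyde.

Step 10
Reactants: 15 rac-6-{1-[2,4-bis(methoxymethoxy)phenyl]-2-hydroxyethoxy}-2,4-bis(methoxymethoxy)-3-(3-methylbut-2-en-1-yl)benzaldehyde
Product: 16 rac-6-{1-[2,4-bis(methoxymethoxy)phenyl]-2-oxoethoxy}-2,4-bis(methoxymethoxy)-3-(3-methylbut-2-en-1-yl)benzaldehyde
Conditions: Dess–Martin periodinane, pyridine, CH2Cl2, 0 °C to rt; short silica pad, used at once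
Reagents that add atoms: none
Why: Dess–Martin oxidation converts the primary alcohol into the aldehyde under near-neutral, non-aqueous conditions that spare the prenyl alkene, the MOM ethers and the aryl aldehyde; the enolisable dialdehyde is not stored.

Step 11
Reactants: 16 rac-6-{1-[2,4-bis(methoxymethoxy)phenyl]-2-oxoethoxy}-2,4-bis(methoxymethoxy)-3-(3-methylbut-2-en-1-yl)benzaldehyde
Product: 17 rac-2-[2,4-bis(methoxymethoxy)phenyl]-3-hydroxy-5,7-bis(methoxymethoxy)-6-(3-methylbut-2-en-1-yl)chroman-4-one (mixture of 2,3-cis and 2,3-trans isomers)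
Conditions: 2-(pentafluorophenyl)-6,7-dihydro-5H-pyrrolo[2,1-c][1,2,4]triazol-2-ium tetrafluoroborate (15 mol%), i-Pr2NEt (30 mol%), degassed toluene (0.02 M), rt, argon
Reagents that add atoms: none
Why: The free carbene adds to the ring A aldehyde, proton transfer gives the aryl-conjugated enaminol (acyl anion equivalent), its carbon attacks the tethered aliphatic aldehyde, and collapse of the adduct releases the carbene and the C4 ketone; the closest known reactions are the carbene-catalysed intramolecular crossed benzoin closures of salicylaldehyde-derived keto ethers to 3-hydroxychroman-4-ones and the benzoin cyclisations of dialdehydes. Ring C closes in a 6-exo-trig mode, the enaminol carbon attacking the exocyclic C=O of the aldehyde. The new C3 carbinol centre is set without external control, biased only by the existing racemic C2 centre (the 2,3-trans isomer with both substituents equatorial should dominate after equilibration through the enediol), and this is irrelevant because C2 and C3 both become sp2 in step 12. The selectivity needed is chemoselectivity: the ring A aldehyde, not the aliphatic one, must become the acyl anion, because an enaminol formed at C3 carries the ring A aryloxide as an α-leaving group and would be diverted to an acyl azolium and on to an aryl ester or a 3-arylcoumarin; the higher acidity of the aryl-substituted carbene adduct and the hindered tertiary α-carbon of the aliphatic aldehyde, which makes it a better acceptor than donor, favour the desired course. The ortho ether tether, high dilution and a weak amine base keep intermolecular benzoin, enolisation at C2 and the 5-exo aldol closure to a dihydrobenzofuran in check, and any 4-hydroxy-3-one regioisomer that still forms is carried to the same flavonol in step 12.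

Step 12
Reactants: 17 rac-2-[2,4-bis(methoxymethoxy)phenyl]-3-hydroxy-5,7-bis(methoxymethoxy)-6-(3-methylbut-2-en-1-yl)chroman-4-one
Product: 19 2-[2,4-bis(methoxymethoxy)phenyl]-3-hydroxy-5,7-bis(methoxymethoxy)-6-(3-methylbut-2-en-1-yl)-4H-chromen-4-one, via chromane-3,4-dione 18 (not isolated)
Conditions: Dess–Martin periodinane (1.2 equiv), pyridine, CH2Cl2, 0 °C to rt; then Et3N (cat.)
Reagents that add atoms: none
Why: Dess–Martin oxidation of the α-ketol gives the 3,4-dione, which enolises through its acidic C2–H to the conjugated 3-hydroxychromen-4-one and so erases both stereocentres; a regioisomeric 4-hydroxy-3-one would be oxidised to the same dione.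

Step 13
Reactants: 19 2-[2,4-bis(methoxymethoxy)phenyl]-3-hydroxy-5,7-bis(methoxymethoxy)-6-(3-methylbut-2-en-1-yl)-4H-chromen-4-one
Product: 20 2-(2,4-dihydroxyphenyl)-3,5,7-trihydroxy-6-(3-methylbut-2-en-1-yl)-4H-chromen-4-one (target)
Conditions: HCl (3 M aq), MeOH, 50 °C, short reaction time
Reagents that add atoms: none
Why: Acid-catalysed acetal exchange with methanol removes all four aryl MOM ethers (the peri C5 ether fastest); moderate temperature and short time are chosen to spare the acid-sensitive prenyl group.

**Compound list**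

1 | phloroglucinol (benzene-1,3,5-triol) | Oc1cc(O)cc(O)c1 | starting material
2 | 3,5-bis(methoxymethoxy)phenol | COCOc1cc(O)cc(OCOC)c1 | intermediate
3 | triisopropyl[3,5-bis(methoxymethoxy)phenoxy]silane | COCOc1cc(OCOC)cc(O[Si](C(C)C)(C(C)C)C(C)C)c1 | intermediate
4 | prenyl bromide (1-bromo-3-methylbut-2-ene) | CC(C)=CCBr | starting material
5 | {2,6-bis(methoxymethoxy)-4-[(triisopropylsilyl)oxy]phenyl}lithium (not isolated) | [Li]c1c(OCOC)cc(O[Si](C(C)C)(C(C)C)C(C)C)cc1OCOC | intermediate
6 | triisopropyl[3,5-bis(methoxymethoxy)-4-(3-methylbut-2-en-1-yl)phenoxy]silane | CC(C)=CCc1c(OCOC)cc(O[Si](C(C)C)(C(C)C)C(C)C)cc1OCOC | intermediate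
7 | 3,5-bis(methoxymethoxy)-4-(3-methylbut-2-en-1-yl)phenol | CC(C)=CCc1c(OCOC)cc(O)cc1OCOC | intermediate
8 | 6-hydroxy-2,4-bis(methoxymethoxy)-3-(3-methylbut-2-en-1-yl)benzaldehyde | CC(C)=CCc1c(OCOC)cc(O)c(C=O)c1OCOC | intermediate
9 | 4-bromoresorcinol (4-bromobenzene-1,3-diol) | Oc1ccc(Br)c(O)c1 | starting material
10 | 1-bromo-2,4-bis(methoxymethoxy)benzene | COCOc1ccc(Br)c(OCOC)c1 | intermediate
11 | (tert-butyldimethylsilyloxy)acetaldehyde | O=CCO[Si](C)(C)C(C)(C)C | starting material
12 | [2,4-bis(methoxymethoxy)phenyl]lithium (not isolated) | [Li]c1ccc(OCOC)cc1OCOC | intermediate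
13 | rac-1-[2,4-bis(methoxymethoxy)phenyl]-2-[(tert-butyldimethylsilyl)oxy]ethan-1-ol | COCOc1ccc(C(O)CO[Si](C)(C)C(C)(C)C)c(OCOC)c1 | intermediate
14 | rac-6-{1-[2,4-bis(methoxymethoxy)phenyl]-2-[(tert-butyldimethylsilyl)oxy]ethoxy}-2,4-bis(methoxymethoxy)-3-(3-methylbut-2-en-1-yl)benzaldehyde | CC(C)=CCc1c(OCOC)cc(OC(CO[Si](C)(C)C(C)(C)C)c2ccc(OCOC)cc2OCOC)c(C=O)c1OCOC | intermediate
15 | rac-6-{1-[2,4-bis(methoxymethoxy)phenyl]-2-hydroxyethoxy}-2,4-bis(methoxymethoxy)-3-(3-methylbut-2-en-1-yl)benzaldehyde | CC(C)=CCc1c(OCOC)cc(OC(CO)c2ccc(OCOC)cc2OCOC)c(C=O)c1OCOC | intermediate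
16 | rac-6-{1-[2,4-bis(methoxymethoxy)phenyl]-2-oxoethoxy}-2,4-bis(methoxymethoxy)-3-(3-methylbut-2-en-1-yl)benzaldehyde (key-step precursor) | CC(C)=CCc1c(OCOC)cc(OC(C=O)c2ccc(OCOC)cc2OCOC)c(C=O)c1OCOC | intermediate
17 | rac-2-[2,4-bis(methoxymethoxy)phenyl]-3-hydroxy-5,7-bis(methoxymethoxy)-6-(3-methylbut-2-en-1-yl)chroman-4-one, 2,3-cis/trans mixture (key-step product) | CC(C)=CCc1c(OCOC)cc2OC(c3ccc(OCOC)cc3OCOC)C(O)C(=O)c2c1OCOC | intermediate
18 | rac-2-[2,4-bis(methoxymethoxy)phenyl]-5,7-bis(methoxymethoxy)-6-(3-methylbut-2-en-1-yl)chromane-3,4-dione (not isolated) | CC(C)=CCc1c(OCOC)cc2OC(c3ccc(OCOC)cc3OCOC)C(=O)C(=O)c2c1OCOC | intermediate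
19 | 2-[2,4-bis(methoxymethoxy)phenyl]-3-hydroxy-5,7-bis(methoxymethoxy)-6-(3-methylbut-2-en-1-yl)-4H-chromen-4-one | CC(C)=CCc1c(OCOC)cc2oc(-c3ccc(OCOC)cc3OCOC)c(O)c(=O)c2c1OCOC | intermediate
20 | 2-(2,4-dihydroxyphenyl)-3,5,7-trihydroxy-6-(3-methylbut-2-en-1-yl)-4H-chromen-4-one (achiral) | CC(C)=CCc1c(O)cc2oc(-c3ccc(O)cc3O)c(O)c(=O)c2c1O | target

**Step count and risks**

Total step count: 13. Longest linear sequence: 11 steps (steps 1–5 and 8–13, from phloroglucinol); the ring B branch has 2 steps (6 and 7).

Steps most likely to fail: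

1. Step 11 (key step). The carbene may engage the aliphatic aldehyde instead of the ring A aldehyde; loss of the ring A aryloxide from C2 (internal redox to an acyl azolium) would then cut the tether. Base-induced enolisation at C2 may also start a 5-exo aldol closure, or carbene addition to the doubly ortho-substituted, electron-rich aldehyde may be too slow. The fallback sets out from 16 and comes back at 19, forming the same C3–C4 bond reductively. SmI2 in THF at −78 °C should reduce the aryl aldehyde to its ketyl, which closes onto the tethered aldehyde (intramolecular pinacol coupling of a dialdehyde) to give rac-2-[2,4-bis(methoxymethoxy)phenyl]-5,7-bis(methoxymethoxy)-6-(3-methylbut-2-en-1-yl)chromane-3,4-diol F1. Double Swern oxidation of the diol (DMSO, (COCl)2, then Et3N, −78 °C) should give dione 18, which enolises to flavonol 19.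

2. Step 8. Elimination or ionisation of the activated, electron-rich benzylic alcohol (silyl enol ether formation, alkylation of the hydrazide) may outpace attack by the hindered, hydrogen-bonded phenol. The fallback sets out from 8 and 10 and comes back at 16. It makes the aryl ether by SN2 at an α-bromo ester, which has no β-hydrogen, and corrects the oxidation levels afterwards. Aryllithium 12, made from 10 as in step 7, is added to ethyl glyoxylate at −78 °C to give rac-ethyl 2-[2,4-bis(methoxymethoxy)phenyl]-2-hydroxyacetate F2. Appel bromination (CBr4, PPh3, CH2Cl2, 0 °C) should give rac-ethyl 2-bromo-2-[2,4-bis(methoxymethoxy)phenyl]acetate F3, used at once. Williamson etherification of phenol 8 with it (K2CO3, DMF, rt) should give rac-ethyl 2-[2,4-bis(methoxymethoxy)phenyl]-2-[2-formyl-3,5-bis(methoxymethoxy)-4-(3-methylbut-2-en-1-yl)phenoxy]acetate F4. LiAlH4 (THF, 0 °C) reduces ester and aryl aldehyde to rac-2-[2,4-bis(methoxymethoxy)phenyl]-2-[2-(hydroxymethyl)-3,5-bis(methoxymethoxy)-4-(3-methylbut-2-en-1-yl)phenoxy]ethan-1-ol F5. Dess–Martin oxidation of both primary alcohols (2.5 equiv, pyridine, CH2Cl2) returns dialdehyde 16.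

3. Step 13. Under protic acid the prenyl alkene may be protonated and captured by the freed C5 or C7 hydroxyl (chroman formation) or by methanol before all four acetals are cleaved. The fallback sets out from 19 and comes back at 20, exchanging the protecting groups without a Brønsted acid. TESOTf with 2,2'-bipyridyl (MeCN, 0 °C to rt) should convert the four aryl MOM ethers into aryl triethylsilyl ethers and silylate the 3-hydroxyl, giving 2-[2,4-bis(triethylsilyloxy)phenyl]-3,5,7-tris(triethylsilyloxy)-6-(3-methylbut-2-en-1-yl)-4H-chromen-4-one F6. KF in MeOH at rt then cleaves the silyl ethers to 20.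

**Further compounds**

F1 | step 11 | rac-2-[2,4-bis(methoxymethoxy)phenyl]-5,7-bis(methoxymethoxy)-6-(3-methylbut-2-en-1-yl)chromane-3,4-diol | CC(C)=CCc1c(OCOC)cc2OC(c3ccc(OCOC)cc3OCOC)C(O)C(O)c2c1OCOC
F2 | step 8 | rac-ethyl 2-[2,4-bis(methoxymethoxy)phenyl]-2-hydroxyacetate | CCOC(=O)C(O)c1ccc(OCOC)cc1OCOC
F3 | step 8 | rac-ethyl 2-bromo-2-[2,4-bis(methoxymethoxy)phenyl]acetate | CCOC(=O)C(Br)c1ccc(OCOC)cc1OCOC
F4 | step 8 | rac-ethyl 2-[2,4-bis(methoxymethoxy)phenyl]-2-[2-formyl-3,5-bis(methoxymethoxy)-4-(3-methylbut-2-en-1-yl)phenoxy]acetate | CCOC(=O)C(Oc1cc(OCOC)c(CC=C(C)C)c(OCOC)c1C=O)c1ccc(OCOC)cc1OCOC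
F5 | step 8 | rac-2-[2,4-bis(methoxymethoxy)phenyl]-2-[2-(hydroxymethyl)-3,5-bis(methoxymethoxy)-4-(3-methylbut-2-en-1-yl)phenoxy]ethan-1-ol | OCC(Oc1cc(OCOC)c(CC=C(C)C)c(OCOC)c1CO)c1ccc(OCOC)cc1OCOC
F6 | step 13 | 2-[2,4-bis(triethylsilyloxy)phenyl]-3,5,7-tris(triethylsilyloxy)-6-(3-methylbut-2-en-1-yl)-4H-chromen-4-one | CC(C)=CCc1c(O[Si](CC)(CC)CC)cc2oc(-c3ccc(O[Si](CC)(CC)CC)cc3O[Si](CC)(CC)CC)c(O[Si](CC)(CC)CC)c(=O)c2c1O[Si](CC)(CC)CC
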